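The earlier runs and the new flask are calculated for substances that don't exist; noise was put on by code.

At the last reading, 20.0 min, the cedar run stood at 7.20 and the elm run at 9.60 moles of target per mole of catalyst charged.

the same everywhere: substrate 0.10 M; free catalyst 0.50 mM
- cedar: partner 0.080 M; run made earlier
- elm: partner 0.18 M; run made earlier
- flask: partner 0.120 M; time 30 min

- cedar (time / min: target / %, substrate / %): 2.50: 1.2, 98.9; 5.00: 1.5, 97.5; 8.00: 2.4, 97.2; 10.0: 2.4, 97.6; 12.0: 2.3, 97.0; 15.0: 3.6, 96.4; 20.0: 3.6, 95.7
- elm (time / min: target / %, substrate / %): 1.00: 0.2, 99.1; 3.00: 1.8, 97.7; 5.00: 1.4, 96.6; 8.00: 3.2, 96.2; 10.0: 2.9, 95.8; 15.0: 4.4, 95.4; 20.0: 4.8, 94.3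

(scatter of a reading: 0.5 percentage points)

- concentration of target at 30 min, in M
- concentration of substrate at 30 min, in M

- the earlier runs were read with a standard deviation of 0.5 percentage points

The asked flask's partner lies between those of the two runs, so this reckoning takes their mean. In the cedar run, target rose 3.00-fold while time rose 8.00-fold, whose square root is 2.83, so the mean is carried to 30 min by the square root of time. That gives 10.3 turns, a turn count being target formed per catalyst charged (the turnover number), so target is 5.14% of the substrate charged.

The forecast gave 5.20% target (4.50% to 6.10%) and 93.8% substrate (92.5% to 94.8%), saying: “This looks like catalyst decay or inhibition rather than substrate depletion”.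

The asked flask gives 5.32% target and 94.2% substrate, within the forecast's margins, which is 10.6 turns.

    substrate + free catalyst → catalyst intermediate A (k = 7.98 L mol⁻¹ s⁻¹)
    catalyst intermediate A → catalyst intermediate B (k = 21.4 s⁻¹)
    partner + catalyst intermediate B ⇌ catalyst intermediate C (K = 7.13 L mol⁻¹, k = 2.62 L mol⁻¹ s⁻¹)
    catalyst intermediate C → by-product + catalyst intermediate D (k = 0.0488 s⁻¹)
    catalyst intermediate D → free catalyst + target (k = 0.245 s⁻¹)
    2 partner → self-condensation product (k = 0.0268 L mol⁻¹ s⁻¹)

At 30.0 min in the asked flask, catalyst intermediate B, the resting state, holds 93.7% of the catalyst charged. Taken back to 15.0 min by the same square root, the 10.3 turns give 3.64% target, and the asked flask holds 3.85%.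

A neighbour flask, like the asked one but for its catalyst, has a quarter of the catalyst, so 10.3 turns give 1.34% target there. The computed neighbour flask holds 1.42% at 30.0 min, which is 11.0 turns.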